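**Retrosynthetic overview**
- Target ⇒ 1-(6-hydroxy-2,3-dimethoxyphenyl)-3-(2,3,5,6-tetramethoxyphenyl)propane-1,3-dione, by acid cyclodehydration (O1–C2 bond of the pyranone).
- Diketone ⇒ 6-hydroxy-2,3-dimethoxyacetophenone + 2,3,5,6-tetramethoxybenzoyl chloride, by intermolecular Claisen condensation of the dilithium enolate (CH2–CO bond, the key C–C bond).
- Acetophenone ⇒ 3,4-dimethoxyphenol: MOM ether, ortho-lithiation between the two oxygens, acetaldehyde, oxidation, MOM removal.
- Aroyl chloride ⇒ 1,2,4,5-tetramethoxybenzene: ortho-lithiation, CO2, oxalyl chloride.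
- Ring order: both benzene rings (A and B) are bought intact; the pyranone C ring is the only ring made and is closed last.

Assumption: the target has no stereocentre and is achiral, so "single enantiomer" needs no stereocontrol; the one stereocentre met on the way (in 5, racemic) is destroyed in step 3.

**Step 1**
Reactants: 1 3,4-dimethoxyphenol
Product: 3 1,2-dimethoxy-4-(methoxymethoxy)benzene, via sodium 3,4-dimethoxyphenoxide 2 (not isolated)
Conditions: NaH (1.2 equiv), DMF, 0 °C; then MOMCl (1.2 equiv), 0 °C → rt
Reagents that add atoms: chloromethyl methyl ether (MOMCl), COCCl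
Why: Williamson-type O-alkylation of the phenoxide with the very reactive α-chloro ether installs the MOM group, which protects the phenol and acts as the directing group for step 2.

**Step 2**
Reactants: 3 1,2-dimethoxy-4-(methoxymethoxy)benzene
Product: 5 rac-1-[2,3-dimethoxy-6-(methoxymethoxy)phenyl]ethan-1-ol, via aryllithium 4 (not isolated)
Conditions: n-BuLi (1.2 equiv), TMEDA, THF, 0 °C → rt, 1 h; then MeCHO (3 equiv), −78 °C → rt; H2O
Reagents that add atoms: acetaldehyde, CC=O
Why: Directed ortho-metalation removes the proton flanked by OMOM and OMe (cooperative direction by both oxygens), and the aryllithium adds 1,2 to acetaldehyde; the new carbinol centre forms racemic and is erased in step 3.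

**Step 3**
Reactants: 5 rac-1-[2,3-dimethoxy-6-(methoxymethoxy)phenyl]ethan-1-ol
Product: 6 1-[2,3-dimethoxy-6-(methoxymethoxy)phenyl]ethan-1-one
Conditions: Dess–Martin periodinane (1.3 equiv), CH2Cl2, rt
Reagents that add atoms: none
Why: Dess–Martin oxidation converts the hindered secondary benzylic alcohol into the aryl methyl ketone under near-neutral conditions that leave the MOM acetal and the electron-rich ring untouched.

**Step 4**
Reactants: 6 1-[2,3-dimethoxy-6-(methoxymethoxy)phenyl]ethan-1-one
Product: 7 1-(6-hydroxy-2,3-dimethoxyphenyl)ethan-1-one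
Conditions: 3 M HCl, MeOH, 50 °C
Reagents that add atoms: none
Why: Acid-catalysed acetal cleavage (transacetalisation to methanol) removes the MOM group, while aryl methyl ethers are inert to dilute HCl and the freed phenol is stabilised by hydrogen bonding to the ketone.

**Step 5**
Reactants: 8 1,2,4,5-tetramethoxybenzene
Product: 10 2,3,5,6-tetramethoxybenzoic acid, via aryllithium 9 (not isolated)
Conditions: n-BuLi (1.05 equiv), TMEDA, THF, 0 °C → rt; then CO2 (g, excess), −78 °C → rt; aq. HCl
Reagents that add atoms: carbon dioxide, O=C=O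
Why: Directed ortho-metalation at one of the two equivalent ring positions (each flanked by two methoxy groups) followed by carboxylation of the aryllithium; only one regioisomer is possible.

**Step 6**
Reactants: 10 2,3,5,6-tetramethoxybenzoic acid
Product: 11 2,3,5,6-tetramethoxybenzoyl chloride
Conditions: (COCl)2 (1.5 equiv), DMF (cat.), CH2Cl2, 0 °C → rt; evaporate, use crude
Reagents that add atoms: oxalyl chloride, O=C(Cl)C(=O)Cl
Why: Vilsmeier-catalysed acid chloride formation, driven by loss of CO, CO2 and HCl, works under mild non-acidic conditions suited to the electron-rich ring.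

**Step 7**
Reactants: 7 1-(6-hydroxy-2,3-dimethoxyphenyl)ethan-1-one; 11 2,3,5,6-tetramethoxybenzoyl chloride
Product: 13 1-(6-hydroxy-2,3-dimethoxyphenyl)-3-(2,3,5,6-tetramethoxyphenyl)propane-1,3-dione, via dilithium phenoxide-enolate 12 (not isolated)
Conditions: LiHMDS (4 equiv), THF, −78 → −10 °C, 2 h; then 11 (1.05 equiv) in THF, −78 °C → rt; aq. HCl
Reagents that add atoms: none
Why: Intermolecular (crossed) Claisen condensation in which the dianion is acylated at its more nucleophilic enolate carbon by the non-enolisable aroyl chloride, and the excess base stores the acidic 1,3-diketone as its salt so that no second acylation occurs.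

**Step 8**
Reactants: 13 1-(6-hydroxy-2,3-dimethoxyphenyl)-3-(2,3,5,6-tetramethoxyphenyl)propane-1,3-dione
Product: 14 5,6,2',3',5',6'-hexamethoxyflavone
Conditions: H2SO4 (cat., 0.5% v/v), AcOH, 95 °C, 2–3 h; pour onto ice
Reagents that add atoms: none
Why: Acid-catalysed cyclodehydration, in which the phenol adds to the aryl ketone to give a hemiketal that loses water to the aromatic γ-pyrone; no stereocentre is formed.

**Compound list**
1 | 3,4-dimethoxyphenol | COc1ccc(O)cc1OC | starting material
2 | sodium 3,4-dimethoxyphenoxide | [Na+].[O-]c1ccc(OC)c(OC)c1 | intermediate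
3 | 1,2-dimethoxy-4-(methoxymethoxy)benzene | COCOc1ccc(OC)c(OC)c1 | intermediate
4 | [2,3-dimethoxy-6-(methoxymethoxy)phenyl]lithium | [Li]c1c(OCOC)ccc(OC)c1OC | intermediate
5 | rac-1-[2,3-dimethoxy-6-(methoxymethoxy)phenyl]ethan-1-ol (racemic) | CC(O)c1c(OCOC)ccc(OC)c1OC | intermediate
6 | 1-[2,3-dimethoxy-6-(methoxymethoxy)phenyl]ethan-1-one | CC(=O)c1c(OCOC)ccc(OC)c1OC | intermediate
7 | 1-(6-hydroxy-2,3-dimethoxyphenyl)ethan-1-one (2'-hydroxy-5',6'-dimethoxyacetophenone) | CC(=O)c1c(O)ccc(OC)c1OC | intermediate
8 | 1,2,4,5-tetramethoxybenzene | COc1cc(OC)c(OC)cc1OC | starting material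
9 | (2,3,5,6-tetramethoxyphenyl)lithium | [Li]c1c(OC)c(OC)cc(OC)c1OC | intermediate
10 | 2,3,5,6-tetramethoxybenzoic acid | COc1cc(OC)c(OC)c(C(=O)O)c1OC | intermediate
11 | 2,3,5,6-tetramethoxybenzoyl chloride | COc1cc(OC)c(OC)c(C(=O)Cl)c1OC | intermediate
12 | dilithium phenoxide-enolate of 7 (dilithium 2-(1-oxidoethenyl)-3,4-dimethoxyphenolate) | [Li+].[Li+].C=C([O-])c1c([O-])ccc(OC)c1OC | intermediate
13 | 1-(6-hydroxy-2,3-dimethoxyphenyl)-3-(2,3,5,6-tetramethoxyphenyl)propane-1,3-dione (keto form; largely enolised) | COc1cc(OC)c(OC)c(C(=O)CC(=O)c2c(O)ccc(OC)c2OC)c1OC | intermediate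
14 | 5,6,2',3',5',6'-hexamethoxyflavone (5,6-dimethoxy-2-(2,3,5,6-tetramethoxyphenyl)-4H-chromen-4-one; achiral) | COc1cc(OC)c(OC)c(-c2cc(=O)c3c(OC)c(OC)ccc3o2)c1OC | target

**Summary**
Total step count: 8 (steps 1–4 make fragment 7, steps 5–6 make fragment 11, steps 7–8 join them and close the ring).
Longest linear sequence: 6 steps (1 → 3 → 5 → 6 → 7 → 13 → 14; steps 1, 2, 3, 4, 7, 8).

**Steps most likely to fail, with fallbacks**

Step 7 (most at risk). The aroyl chloride is di-ortho-substituted, so C-acylation may be slow and O-acylation or silylamide formation with LiHMDS can compete. The fallback sets out from 7 and 8 and comes back to the route at 14, by-passing 11 and 13. Compound 8 is lithiated as in step 5 (giving 9) but trapped with DMF to give 2,3,5,6-tetramethoxybenzaldehyde F2. A Claisen–Schmidt aldol condensation of 7 with this aldehyde (KOH, EtOH, rt) gives (E)-1-(6-hydroxy-2,3-dimethoxyphenyl)-3-(2,3,5,6-tetramethoxyphenyl)prop-2-en-1-one F3. Oxidative cyclisation of this 2'-hydroxychalcone with catalytic I2 in DMSO at 120 °C then closes the pyranone and delivers 14 directly.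

Step 2. Acetaldehyde can be enolised by the hindered aryllithium or be of poor quality, returning 3, and lithiation may be incomplete. The fallback sets out from 3 and comes back at 5. Compound 3 is lithiated in the same way (giving 4) but trapped with the non-enolisable electrophile DMF to give 2,3-dimethoxy-6-(methoxymethoxy)benzaldehyde F1, which is purified. Addition of MeMgBr (THF, 0 °C) to this aldehyde then gives carbinol 5, so the side chain is built in two one-carbon operations instead of one two-carbon addition.

Step 8. Hot acid can partly cleave the 5-methoxy group peri to the C4 carbonyl, giving mixtures. The fallback sets out from 13 and comes back at 14. The cyclisation is run as before and the crude mixture is treated with BCl3 (CH2Cl2, −20 → 0 °C), which cleaves only the chelating peri methoxy group. This converges all material on 5-hydroxy-6-methoxy-2-(2,3,5,6-tetramethoxyphenyl)-4H-chromen-4-one F4. Re-methylation of the chelated phenol with MeI and K2CO3 in DMF at 50 °C then gives 14.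

**Further compounds**
F1 | step 2 | 2,3-dimethoxy-6-(methoxymethoxy)benzaldehyde | COCOc1ccc(OC)c(OC)c1C=O
F2 | step 7 | 2,3,5,6-tetramethoxybenzaldehyde | COc1cc(OC)c(OC)c(C=O)c1OC
F3 | step 7 | (E)-1-(6-hydroxy-2,3-dimethoxyphenyl)-3-(2,3,5,6-tetramethoxyphenyl)prop-2-en-1-one | COc1cc(OC)c(OC)c(/C=C/C(=O)c2c(O)ccc(OC)c2OC)c1OC
F4 | step 8 | 5-hydroxy-6-methoxy-2-(2,3,5,6-tetramethoxyphenyl)-4H-chromen-4-one | COc1cc(OC)c(OC)c(-c2cc(=O)c3c(O)c(OC)ccc3o2)c1OC
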